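**Plan**
1. Retrosynthesis first cuts the ester C(=O)–O3 bond (late acylation of the 3-OH). It then cuts C3–C4 and O1–C8a together, which opens ring C into a ring-A 2-bromobenzyl bromide and a ring-B α-oxygenated aryl ketone.
2. Enabling feature: C2 carries both O1 and ring B, so at the ketone oxidation level O1–C2=C3 is an enolate with two nucleophilic ends (C3 and O1). On ring A, the benzylic C4 and the ring carbon C8a (meta to O5 and O7) can both carry bromide, so a 1,3-dinucleophile meets a 1,3-dielectrophile.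
3. Forward: the ring-A half (steps 1–3) and the ring-B half (steps 4–5) are made separately. Ring C then closes in one flask, C3–C4 by enolate benzylation and O1–C8a by copper-catalysed O-arylation, to give a 3-(methoxymethoxy)-4H-chromene, which is unmasked to the racemic flavan-3-one.
4. Stereochemistry: C2 and C3 are set together by asymmetric transfer hydrogenation with dynamic kinetic resolution. C2 epimerises through the enol, hydride adds to C3 anti to ring B (2,3-cis), and the catalyst fixes 2R,3R.
5. End game: Steglich acylation with 3,5-bis(benzyloxy)-4-methoxybenzoic acid, then hydrogenolysis of six benzyl ethers.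

Key step: step 6

Assumption: RuCl(p-cymene)[(R,R)-TsDPEN] is taken as the catalyst enantiomer that gives the (3R)-alcohol from this non-aryl cyclic ketone. The sense is assigned by analogy with α-aryl benzo-fused cyclic ketones and is not established for this ring system; the (S,S)-complex is the mirror-image choice.

**Step 1**
Reactants: 1 1,3-bis(benzyloxy)-5-bromobenzene
Product: 3 2,4-bis(benzyloxy)-6-bromobenzaldehyde, via aryl iminium chloride 2 (not isolated)
Conditions: POCl3, DMF, 0 → 70 °C; then ice/H2O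
Reagents that add atoms: N,N-dimethylformamide CN(C)C=O; water O
Why: Vilsmeier–Haack formylation; attack should occur mainly at the position para to one benzyloxy group and ortho to the other (next to Br), because the position between the two benzyloxy groups is more hindered, and the minor regioisomer is removed by crystallisation.

**Step 2**
Reactants: 3 2,4-bis(benzyloxy)-6-bromobenzaldehyde
Product: 4 [2,4-bis(benzyloxy)-6-bromophenyl]methanol
Conditions: NaBH4, MeOH/THF, 0 °C
Reagents that add atoms: none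
Why: Borohydride reduction of an aryl aldehyde; the aryl bromide and benzyl ethers are inert.

**Step 3**
Reactants: 4 [2,4-bis(benzyloxy)-6-bromophenyl]methanol
Product: 5 1,5-bis(benzyloxy)-3-bromo-2-(bromomethyl)benzene
Conditions: PBr3, CH2Cl2, 0 °C; used at once without storage
Reagents that add atoms: phosphorus tribromide BrP(Br)Br
Why: Conversion of a benzylic alcohol into the bromide through its phosphite ester (SN2); the electron-rich benzylic bromide is prone to ionisation and is therefore taken directly into step 6.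

**Step 4**
Reactants: 6 3,4-bis(benzyloxy)benzaldehyde
Product: 7 1-[3,4-bis(benzyloxy)phenyl]-2-hydroxyethan-1-one
Conditions: paraformaldehyde, 3-benzyl-5-(2-hydroxyethyl)-4-methylthiazolium chloride (10 mol %), iPr2NEt, THF, 60 °C
Reagents that add atoms: paraformaldehyde (as formaldehyde) C=O
Why: Carbene-catalysed cross-acyloin reaction (hydroxymethylation by polarity reversal): the Breslow intermediate of the aryl aldehyde adds as an acyl anion to formaldehyde, the more electrophilic and non-enolisable partner, and gives the α-hydroxy ketone.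

**Step 5**
Reactants: 7 1-[3,4-bis(benzyloxy)phenyl]-2-hydroxyethan-1-one
Product: 8 1-[3,4-bis(benzyloxy)phenyl]-2-(methoxymethoxy)ethan-1-one
Conditions: MOMCl, iPr2NEt, CH2Cl2, 0 °C → rt
Reagents that add atoms: chloromethyl methyl ether COCCl
Why: O-alkylation of the primary alcohol to the MOM acetal; this group is chosen because, unlike a silyl or acyl group, it cannot migrate to the enolate oxygen in step 6, and it can later be cleaved at the acetal carbon without protonating the enol ether.

**Step 6**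
Reactants: 8 1-[3,4-bis(benzyloxy)phenyl]-2-(methoxymethoxy)ethan-1-one; 5 1,5-bis(benzyloxy)-3-bromo-2-(bromomethyl)benzene
Product: 10 5,7-bis(benzyloxy)-2-[3,4-bis(benzyloxy)phenyl]-3-(methoxymethoxy)-4H-chromene, via C-benzylated bromo ketone 9 (not isolated)
Conditions: LiN(SiMe3)2 (1.05 equiv), THF, −78 °C; 5, −78 °C → rt; then solvent exchange to DMF, CuI (10 mol %), 1,10-phenanthroline (20 mol %), Cs2CO3 (2 equiv), 100 °C, same flask
Reagents that add atoms: none
Why: The chelated lithium Z-enolate of 8 is benzylated at C3 by the benzylic bromide of 5 (SN2, C3–C4 bond); carbonate then re-enolises 9 at its only α-hydrogen, and the enolate oxygen O1 is arylated at C8a through oxidative addition of the aryl bromide to monovalent copper and C–O reductive elimination (O1–C8a bond). The closest known reaction type is the domino C-benzylation/Ullmann O-arylation of enolisable carbonyl compounds with 2-bromobenzyl bromides to 4H-chromenes, together with the intramolecular O-arylation of ketone enolates. Ring C closes as a six-membered ring by attack of the enolate oxygen on the ring-A carbon, exo with respect to the departing bromide and with the enolate C2=C3 bond inside the new ring. No stereocentre is set: C2 and C3 are sp2 in 10 and the C3 centre of racemic 9 is erased, so 10 is achiral. The step needs C- over O-benzylation (lithium counter-ion in THF, soft benzylic bromide), mono-alkylation (stoichiometry and the hindered tertiary α-carbon of 9) and O- over C-arylation (C-arylation would close a four-membered ring); the regiochemistry on ring A is fixed by the positions of CH2Br and Br, and the non-migrating MOM group keeps O1 as the only oxygen nucleophile.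

**Step 7**
Reactants: 10 5,7-bis(benzyloxy)-2-[3,4-bis(benzyloxy)phenyl]-3-(methoxymethoxy)-4H-chromene
Product: 13 rac-5,7-bis(benzyloxy)-2-[3,4-bis(benzyloxy)phenyl]chroman-3-one, via bromomethyl enol ether 11 (not isolated), via enol 12 (not isolated)
Conditions: Me2BBr, CH2Cl2, −78 °C, argon; then aqueous NaHCO3
Reagents that add atoms: none
Why: Lewis-acid cleavage of a MOM acetal: boron binds the methoxy oxygen and bromide gives the bromomethyl ether 11, which hydrolyses at work-up to the enol 12; 12 tautomerises by protonation at C2 (directed by the C3 oxygen) to the ketone, no protic acid touches the enol ether, the benzyl ethers survive at −78 °C, and C2 is formed racemic.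

**Step 8**
Reactants: 13 rac-5,7-bis(benzyloxy)-2-[3,4-bis(benzyloxy)phenyl]chroman-3-one
Product: 14 (2R,3R)-5,7-bis(benzyloxy)-2-[3,4-bis(benzyloxy)phenyl]chroman-3-ol
Conditions: RuCl(p-cymene)[(R,R)-TsDPEN] (2 mol %), HCO2H/Et3N (2:5), DMF, 40 °C, argon
Reagents that add atoms: none
Why: Noyori asymmetric transfer hydrogenation with dynamic kinetic resolution of an α-aryl cyclic ketone: C2 (benzylic, α-aryloxy, α-keto) should epimerise through the enol 12 under the amine faster than reduction; hydride is delivered to C3 anti to the C2 aryl group, so the 2,3-cis alcohol should form, and the chiral ruthenium hydride fixes 3R and thereby selects the 2R ketone.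

**Step 9**
Reactants: 15 methyl 3,5-dihydroxy-4-methoxybenzoate
Product: 16 methyl 3,5-bis(benzyloxy)-4-methoxybenzoate
Conditions: BnBr, K2CO3, DMF, 60 °C
Reagents that add atoms: benzyl bromide BrCc1ccccc1
Why: Williamson ether synthesis on both phenols; the ester and the aryl methyl ether are untouched.

**Step 10**
Reactants: 16 methyl 3,5-bis(benzyloxy)-4-methoxybenzoate
Product: 17 3,5-bis(benzyloxy)-4-methoxybenzoic acid
Conditions: LiOH, THF/MeOH/H2O, 50 °C; then 1 M HCl
Reagents that add atoms: lithium hydroxide [Li+].[OH-]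
Why: Saponification of the methyl ester; the benzyl and methyl aryl ethers are stable to hydroxide.

**Step 11**
Reactants: 14 (2R,3R)-5,7-bis(benzyloxy)-2-[3,4-bis(benzyloxy)phenyl]chroman-3-ol; 17 3,5-bis(benzyloxy)-4-methoxybenzoic acid
Product: 18 (2R,3R)-5,7-bis(benzyloxy)-2-[3,4-bis(benzyloxy)phenyl]chroman-3-yl 3,5-bis(benzyloxy)-4-methoxybenzoate
Conditions: DCC, DMAP, CH2Cl2, 0 °C → rt
Reagents that add atoms: none
Why: Steglich esterification of the only free hydroxyl group; the C3–O bond is not broken, so the configuration is retained, and all phenols are masked.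

**Step 12**
Reactants: 18 (2R,3R)-5,7-bis(benzyloxy)-2-[3,4-bis(benzyloxy)phenyl]chroman-3-yl 3,5-bis(benzyloxy)-4-methoxybenzoate
Product: 19 epicatechin 3-O-(4-O-methylgallate)
Conditions: H2 (1 atm), Pd(OH)2/C, THF/MeOH, rt
Reagents that add atoms: none
Why: Hydrogenolysis of six aryl benzyl ethers; the ester and the aryl methyl ether are inert, mild pressure and short contact should spare the benzylic C2–O1 bond, and no stereocentre is touched.

**Compound list**
1 | 1,3-bis(benzyloxy)-5-bromobenzene | Brc1cc(OCc2ccccc2)cc(OCc2ccccc2)c1 | starting material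
2 | N-{[2,4-bis(benzyloxy)-6-bromophenyl]methylidene}-N-methylmethanaminium chloride | C[N+](C)=Cc1c(Br)cc(OCc2ccccc2)cc1OCc1ccccc1.[Cl-] | intermediate
3 | 2,4-bis(benzyloxy)-6-bromobenzaldehyde | O=Cc1c(Br)cc(OCc2ccccc2)cc1OCc1ccccc1 | intermediate
4 | [2,4-bis(benzyloxy)-6-bromophenyl]methanol | OCc1c(Br)cc(OCc2ccccc2)cc1OCc1ccccc1 | intermediate
5 | 1,5-bis(benzyloxy)-3-bromo-2-(bromomethyl)benzene | BrCc1c(Br)cc(OCc2ccccc2)cc1OCc1ccccc1 | intermediate
6 | 3,4-bis(benzyloxy)benzaldehyde | O=Cc1ccc(OCc2ccccc2)c(OCc2ccccc2)c1 | starting material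
7 | 1-[3,4-bis(benzyloxy)phenyl]-2-hydroxyethan-1-one | OCC(=O)c1ccc(OCc2ccccc2)c(OCc2ccccc2)c1 | intermediate
8 | 1-[3,4-bis(benzyloxy)phenyl]-2-(methoxymethoxy)ethan-1-one | COCOCC(=O)c1ccc(OCc2ccccc2)c(OCc2ccccc2)c1 | intermediate
9 | rac-1-[3,4-bis(benzyloxy)phenyl]-3-[2,4-bis(benzyloxy)-6-bromophenyl]-2-(methoxymethoxy)propan-1-one | COCOC(Cc1c(Br)cc(OCc2ccccc2)cc1OCc1ccccc1)C(=O)c1ccc(OCc2ccccc2)c(OCc2ccccc2)c1 | intermediate
10 | 5,7-bis(benzyloxy)-2-[3,4-bis(benzyloxy)phenyl]-3-(methoxymethoxy)-4H-chromene | COCOC1=C(c2ccc(OCc3ccccc3)c(OCc3ccccc3)c2)Oc2cc(OCc3ccccc3)cc(OCc3ccccc3)c2C1 | intermediate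
11 | 5,7-bis(benzyloxy)-2-[3,4-bis(benzyloxy)phenyl]-3-(bromomethoxy)-4H-chromene | BrCOC1=C(c2ccc(OCc3ccccc3)c(OCc3ccccc3)c2)Oc2cc(OCc3ccccc3)cc(OCc3ccccc3)c2C1 | intermediate
12 | 5,7-bis(benzyloxy)-2-[3,4-bis(benzyloxy)phenyl]-4H-chromen-3-ol | OC1=C(c2ccc(OCc3ccccc3)c(OCc3ccccc3)c2)Oc2cc(OCc3ccccc3)cc(OCc3ccccc3)c2C1 | intermediate
13 | rac-5,7-bis(benzyloxy)-2-[3,4-bis(benzyloxy)phenyl]chroman-3-one | O=C1Cc2c(OCc3ccccc3)cc(OCc3ccccc3)cc2OC1c1ccc(OCc2ccccc2)c(OCc2ccccc2)c1 | intermediate
14 | (2R,3R)-5,7-bis(benzyloxy)-2-[3,4-bis(benzyloxy)phenyl]chroman-3-ol | O[C@@H]1Cc2c(OCc3ccccc3)cc(OCc3ccccc3)cc2O[C@@H]1c1ccc(OCc2ccccc2)c(OCc2ccccc2)c1 | intermediate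
15 | methyl 3,5-dihydroxy-4-methoxybenzoate | COC(=O)c1cc(O)c(OC)c(O)c1 | starting material
16 | methyl 3,5-bis(benzyloxy)-4-methoxybenzoate | COC(=O)c1cc(OCc2ccccc2)c(OC)c(OCc2ccccc2)c1 | intermediate
17 | 3,5-bis(benzyloxy)-4-methoxybenzoic acid | COc1c(OCc2ccccc2)cc(C(=O)O)cc1OCc1ccccc1 | intermediate
18 | (2R,3R)-5,7-bis(benzyloxy)-2-[3,4-bis(benzyloxy)phenyl]chroman-3-yl 3,5-bis(benzyloxy)-4-methoxybenzoate | COc1c(OCc2ccccc2)cc(C(=O)O[C@@H]2Cc3c(OCc4ccccc4)cc(OCc4ccccc4)cc3O[C@@H]2c2ccc(OCc3ccccc3)c(OCc3ccccc3)c2)cc1OCc1ccccc1 | intermediate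
19 | epicatechin 3-O-(4-O-methylgallate), (2R,3R) | COc1c(O)cc(C(=O)O[C@@H]2Cc3c(O)cc(O)cc3O[C@@H]2c2ccc(O)c(O)c2)cc1O | target

**Totals**
Total step count: 12. Longest linear sequence: 8 (steps 1, 2, 3, 6, 7, 8, 11, 12).

**Steps most likely to fail**

Step 6. The copper-mediated O-arylation of the hindered, tetrasubstituted enolate of 9 may stall or give way to protodebromination of ring A, and the first stage may lose material to O-benzylation or double benzylation. The fallback sets out from 9, isolated by aqueous quench before copper is added, and replaces the enolate by an sp3 alkoxide as the oxygen nucleophile. NaBH4 in MeOH/THF reduces the ketone to 1-[3,4-bis(benzyloxy)phenyl]-3-[2,4-bis(benzyloxy)-6-bromophenyl]-2-(methoxymethoxy)propan-1-ol F1. Intramolecular palladium-catalysed C–O coupling of the secondary alkoxide with the aryl bromide (Pd(OAc)2, 2-(di-tert-butylphosphino)-1,1'-binaphthyl, Cs2CO3, toluene, 80 °C) closes ring C to 5,7-bis(benzyloxy)-2-[3,4-bis(benzyloxy)phenyl]-3-(methoxymethoxy)chromane F2. HCl in MeOH removes the now ordinary alkyl MOM ether to give 5,7-bis(benzyloxy)-2-[3,4-bis(benzyloxy)phenyl]chroman-3-ol F3 as a mixture of racemic cis and trans isomers. Dess–Martin oxidation of F3 gives the ketone, and the fallback comes back to the route at 13.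

Step 8. Epimerisation at C2 may be slower than reduction, so that the step becomes a simple kinetic resolution; the catalyst may also discriminate poorly between the faces of a ketone that is not conjugated to an arene, or act with the opposite sense. The fallback sets out from 13 and separates the setting of relative and absolute configuration. LiBH(s-Bu)3 in THF at −78 °C should give, by attack anti to ring B, rac-cis-5,7-bis(benzyloxy)-2-[3,4-bis(benzyloxy)phenyl]chroman-3-ol F4. Steglich esterification with (2S)-2-methoxy-2-phenylacetic acid (DCC, DMAP) gives two diastereomeric esters, which are separated by chromatography or crystallisation: (2R,3R)-5,7-bis(benzyloxy)-2-[3,4-bis(benzyloxy)phenyl]chroman-3-yl (2S)-2-methoxy-2-phenylacetate F5 and (2S,3S)-5,7-bis(benzyloxy)-2-[3,4-bis(benzyloxy)phenyl]chroman-3-yl (2S)-2-methoxy-2-phenylacetate F6. Methanolysis of F5 (K2CO3, MeOH/THF) releases the alcohol, and the fallback comes back to the route at 14.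

Step 7. The Lewis acid or adventitious HBr may protonate C3 of the electron-rich enol ether instead of cleaving the acetal; the C2 oxocarbenium ion would then be trapped by water at work-up and ring C would open. The fallback sets out from 7 and changes the unmasking to a fluoride-triggered fragmentation in which no acid is present. 2-(Trimethylsilyl)ethoxymethyl chloride and iPr2NEt give 1-[3,4-bis(benzyloxy)phenyl]-2-{[2-(trimethylsilyl)ethoxy]methoxy}ethan-1-one F7. Under the conditions of step 6 with 5, F7 gives, through rac-1-[3,4-bis(benzyloxy)phenyl]-3-[2,4-bis(benzyloxy)-6-bromophenyl]-2-{[2-(trimethylsilyl)ethoxy]methoxy}propan-1-one F8 (not isolated), 5,7-bis(benzyloxy)-2-[3,4-bis(benzyloxy)phenyl]-3-{[2-(trimethylsilyl)ethoxy]methoxy}-4H-chromene F9. Bu4NF in THF at 50 °C under argon, followed by an acetic acid quench, fragments the acetal from silicon and releases the enolate, which is protonated at C2; the fallback comes back to the route at 13.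

**Further compounds**
F1 | step 6 | 1-[3,4-bis(benzyloxy)phenyl]-3-[2,4-bis(benzyloxy)-6-bromophenyl]-2-(methoxymethoxy)propan-1-ol (racemic diastereomer mixture) | COCOC(Cc1c(Br)cc(OCc2ccccc2)cc1OCc1ccccc1)C(O)c1ccc(OCc2ccccc2)c(OCc2ccccc2)c1
F2 | step 6 | 5,7-bis(benzyloxy)-2-[3,4-bis(benzyloxy)phenyl]-3-(methoxymethoxy)chromane (racemic cis/trans mixture) | COCOC1Cc2c(OCc3ccccc3)cc(OCc3ccccc3)cc2OC1c1ccc(OCc2ccccc2)c(OCc2ccccc2)c1
F3 | step 6 | 5,7-bis(benzyloxy)-2-[3,4-bis(benzyloxy)phenyl]chroman-3-ol (racemic cis/trans mixture) | OC1Cc2c(OCc3ccccc3)cc(OCc3ccccc3)cc2OC1c1ccc(OCc2ccccc2)c(OCc2ccccc2)c1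
F4 | step 8 | rac-cis-5,7-bis(benzyloxy)-2-[3,4-bis(benzyloxy)phenyl]chroman-3-ol (both enantiomers) | O[C@@H]1Cc2c(OCc3ccccc3)cc(OCc3ccccc3)cc2O[C@@H]1c1ccc(OCc2ccccc2)c(OCc2ccccc2)c1.O[C@H]1Cc2c(OCc3ccccc3)cc(OCc3ccccc3)cc2O[C@H]1c1ccc(OCc2ccccc2)c(OCc2ccccc2)c1
F5 | step 8 | (2R,3R)-5,7-bis(benzyloxy)-2-[3,4-bis(benzyloxy)phenyl]chroman-3-yl (2S)-2-methoxy-2-phenylacetate | CO[C@H](C(=O)O[C@@H]1Cc2c(OCc3ccccc3)cc(OCc3ccccc3)cc2O[C@@H]1c1ccc(OCc2ccccc2)c(OCc2ccccc2)c1)c1ccccc1
F6 | step 8 | (2S,3S)-5,7-bis(benzyloxy)-2-[3,4-bis(benzyloxy)phenyl]chroman-3-yl (2S)-2-methoxy-2-phenylacetate | CO[C@H](C(=O)O[C@H]1Cc2c(OCc3ccccc3)cc(OCc3ccccc3)cc2O[C@H]1c1ccc(OCc2ccccc2)c(OCc2ccccc2)c1)c1ccccc1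
F7 | step 7 | 1-[3,4-bis(benzyloxy)phenyl]-2-{[2-(trimethylsilyl)ethoxy]methoxy}ethan-1-one | C[Si](C)(C)CCOCOCC(=O)c1ccc(OCc2ccccc2)c(OCc2ccccc2)c1
F8 | step 7 | rac-1-[3,4-bis(benzyloxy)phenyl]-3-[2,4-bis(benzyloxy)-6-bromophenyl]-2-{[2-(trimethylsilyl)ethoxy]methoxy}propan-1-one | C[Si](C)(C)CCOCOC(Cc1c(Br)cc(OCc2ccccc2)cc1OCc1ccccc1)C(=O)c1ccc(OCc2ccccc2)c(OCc2ccccc2)c1
F9 | step 7 | 5,7-bis(benzyloxy)-2-[3,4-bis(benzyloxy)phenyl]-3-{[2-(trimethylsilyl)ethoxy]methoxy}-4H-chromene | C[Si](C)(C)CCOCOC1=C(c2ccc(OCc3ccccc3)c(OCc3ccccc3)c2)Oc2cc(OCc3ccccc3)cc(OCc3ccccc3)c2C1
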